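**Retrosynthetic overview**
1. Target 30 ⇐ enedione acid 29 (directed i-Bu2AlH reduction of one ketone) ⇐ epoxy ketal 28 (acid unmasking) ⇐ hydroxymethyl quinone monoketal 27 (tartrate-mediated nucleophilic epoxidation) ⇐ 4-methoxyphenol 25 (PhI(OAc)2/MeOH dearomatisation, then PMB removal).
2. 25 ⇐ phenol 23 (cross-metathesis) ⇐ cyclobutenone 20 by thermal two-carbon ring expansion (Moore rearrangement): the cyclohexenone ring of the target is first made as the benzene ring of a hydroquinone monomethyl ether, from a four-membered ring.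
3. Enabling feature: in the six-membered carbocycle the ketone carbon and the carbinol carbon are para (1,4), so the ring is a masked hydroquinone. The ketene carbon of the opened cyclobutenone becomes the C=O carbon, the C(OMe) carbon becomes the carbinol carbon, the two alkenyl carbons become the two oxirane carbons, and the two cyclobutene sp2 carbons become C(heptenyl) and C(CH2OH).
4. 20 ⇐ diisopropyl squarate 4 by three regiodefined organolithium additions: (E)-heptenyl; (E)-penta-1,4-dienyl with O-methylation; PMB-oxymethyl with carbonyl transposition.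
5. Ring order: cyclobutene (bought in 4) → benzene (step 7) → cyclohexa-2,5-dienone (step 9) → oxirane (step 11).

Key step: step 7

Assumption: one antipode of diisopropyl tartrate is taken to lead selectively to the (1S,6R)-epoxide 28; whichever does so is used and nothing else depends on the choice.

**Step 1**
Reactants: 1 hept-1-yne
Product: 3 (E)-1-iodohept-1-ene, via (E)-hept-1-enylzirconocene chloride 2 (not isolated)
Conditions: Cp2Zr(H)Cl, THF, rt; then I2, 0 °C
Reagents that add atoms: iodine, II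
Why: syn hydrozirconation of the terminal alkyne places zirconium on the terminal carbon and iododezirconation goes with retention, so the (E)-iodide should form (hydrozirconation–iodination).

**Step 2**
Reactants: 3 (E)-1-iodohept-1-ene; 4 diisopropyl squarate (3,4-di(propan-2-yloxy)cyclobut-3-ene-1,2-dione)
Product: 7 3-[(1E)-hept-1-en-1-yl]-4-(propan-2-yloxy)cyclobut-3-ene-1,2-dione, via (E)-hept-1-enyllithium 5 (not isolated), via lithium alkoxide of the heptenyl adduct 6 (not isolated)
Conditions: t-BuLi (2 equiv), Et2O, −78 °C; then 4, THF, −78 °C; 1 M HCl quench; then 12 M HCl (cat.), CH2Cl2, rt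
Reagents that add atoms: water, O
Why: iodine–lithium exchange with retention of the (E) geometry, 1,2-addition to one carbonyl of the symmetrical squarate and acid-induced collapse of the vinylogous hemiketal (loss of water and propan-2-ol) should give the 3-alkenyl-4-alkoxy dione, a standard squarate substitution.

**Step 3**
Reactants: 8 (E)-1,2-bis(tributylstannyl)ethene; 9 allyl bromide (3-bromoprop-1-ene)
Product: 10 tributyl[(1E)-penta-1,4-dien-1-yl]stannane
Conditions: Pd2(dba)3 (2.5 mol %), P(2-furyl)3 (10 mol %), THF, 50 °C; 8 in twofold excess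
Reagents that add atoms: none
Why: Stille coupling of the allylic bromide at one tin terminus of the excess bis-stannane goes with retention at the alkenyl carbon, so the (E)-1,4-dienylstannane should result.

**Step 4**
Reactants: 10 tributyl[(1E)-penta-1,4-dien-1-yl]stannane; 7 3-[(1E)-hept-1-en-1-yl]-4-(propan-2-yloxy)cyclobut-3-ene-1,2-dione
Product: 13 2-[(1E)-hept-1-en-1-yl]-4-methoxy-4-[(1E)-penta-1,4-dien-1-yl]-3-(propan-2-yloxy)cyclobut-2-en-1-one (racemic), via (E)-penta-1,4-dienyllithium 11 (not isolated), via lithium alkoxide of the dienyl adduct 12 (not isolated)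
Conditions: n-BuLi, THF, −78 °C; then 7, THF, −78 °C; then MeOTf, −78 to 0 °C
Reagents that add atoms: methyl trifluoromethanesulfonate, COS(=O)(=O)C(F)(F)F
Why: tin–lithium exchange keeps the (E) geometry, the alkenyllithium should add only to the carbonyl next to the alkoxy-bearing ring carbon because the other carbonyl is a deactivated vinylogous ester (regioselective 1,2-addition to a 3-alkoxycyclobutenedione), and O-methylation of the lithium alkoxide fixes the tertiary methyl ether, whose racemic quaternary centre is erased in step 7.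

**Step 5**
Reactants: 14 tributyl(iodomethyl)stannane; 15 (4-methoxyphenyl)methanol
Product: 17 tributyl{[(4-methoxybenzyl)oxy]methyl}stannane, via sodium 4-methoxybenzyl alkoxide 16 (not isolated)
Conditions: NaH, THF–DMF, 0 °C to rt
Reagents that add atoms: none
Why: Williamson ether synthesis on the unhindered primary iodide.

**Step 6**
Reactants: 17 tributyl{[(4-methoxybenzyl)oxy]methyl}stannane; 13 2-[(1E)-hept-1-en-1-yl]-4-methoxy-4-[(1E)-penta-1,4-dien-1-yl]-3-(propan-2-yloxy)cyclobut-2-en-1-one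
Product: 20 2-[(1E)-hept-1-en-1-yl]-4-methoxy-3-{[(4-methoxybenzyl)oxy]methyl}-4-[(1E)-penta-1,4-dien-1-yl]cyclobut-2-en-1-one (racemic), via {[(4-methoxybenzyl)oxy]methyl}lithium 18 (not isolated), via lithium alkoxide of the alkoxymethyl adduct 19 (not isolated)
Conditions: n-BuLi (slight deficit), THF, −78 °C; then 13, −78 °C; then 1 M HCl, 0 °C to rt
Reagents that add atoms: water, O
Why: tin–lithium exchange gives the α-alkoxymethyllithium, whose 1,2-addition to the vinylogous ester carbonyl followed by acid hydrolysis (loss of water and propan-2-ol) transposes the carbonyl (Stork–Danheiser-type transposition), and because the ring carbon carrying methoxy and dienyl lies between the two exchanging positions the same cyclobutenone results from 1,2- or 1,4-attack.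

**Step 7**
Reactants: 20 2-[(1E)-hept-1-en-1-yl]-4-methoxy-3-{[(4-methoxybenzyl)oxy]methyl}-4-[(1E)-penta-1,4-dien-1-yl]cyclobut-2-en-1-one
Product: 23 2-[(1E)-hept-1-en-1-yl]-4-methoxy-3-{[(4-methoxybenzyl)oxy]methyl}-6-(prop-2-en-1-yl)phenol, via dienylketene 21 (not isolated), via cyclohexa-2,4-dienone 22 (not isolated)
Conditions: toluene (0.02 M, degassed), 110 °C
Reagents that add atoms: none
Why: Heating should open the cyclobutenone by conrotatory 4π-electrocyclic cleavage of the bond between the carbonyl carbon and the carbon carrying methoxy and dienyl, giving dienylketene 21, which closes and tautomerises to the phenol; the closest known reaction type is the Moore rearrangement of squarate-derived 4-alkenyl-4-alkoxycyclobutenones to hydroquinone monoethers. The six-membered ring is closed by a thermal disrotatory 6π-electrocyclisation that joins the ketene carbon to the terminal carbon of the former 4-alkenyl group, so the four-membered ring grows by two carbons. The only new sp3 centre, the allyl-bearing carbon of 22, is erased by enolisation, so no stereocentre has to be controlled. The step needs inward rotation of the alkenyl group in the ring opening, which the 4-methoxy donor secures by rotating outward (torquoselectivity), and it needs a ketene that meets no internal nucleophile, which the PMB ether on the hydroxymethyl group secures. The substitution pattern is fixed by connectivity alone: the ketene carbon becomes the C–OH carbon flanked by the heptenyl- and allyl-bearing carbons, and the methoxy-bearing carbon lies para to it, flanked by C–H and the carbon bearing the CH2OPMB group.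

**Step 8**
Reactants: 23 2-[(1E)-hept-1-en-1-yl]-4-methoxy-3-{[(4-methoxybenzyl)oxy]methyl}-6-(prop-2-en-1-yl)phenol; 24 tert-butyl methacrylate (tert-butyl 2-methylprop-2-enoate)
Product: 25 tert-butyl (2E)-4-{3-[(1E)-hept-1-en-1-yl]-2-hydroxy-5-methoxy-4-{[(4-methoxybenzyl)oxy]methyl}phenyl}-2-methylbut-2-enoate
Conditions: RuCl2(H2IMes)(=CH-C6H4-2-OiPr) (second-generation Hoveyda–Grubbs catalyst, 5 mol %), 24 (10 equiv), 1,4-benzoquinone (10 mol %), CH2Cl2, 40 °C
Reagents that add atoms: none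
Why: olefin cross-metathesis of the terminal allyl group with the 1,1-disubstituted acrylate should give the trisubstituted enoate as the thermodynamically favoured (E) isomer, while the hindered internal heptenyl alkene should stay out of the reaction.

**Step 9**
Reactants: 25 tert-butyl (2E)-4-{3-[(1E)-hept-1-en-1-yl]-2-hydroxy-5-methoxy-4-{[(4-methoxybenzyl)oxy]methyl}phenyl}-2-methylbut-2-enoate
Product: 26 tert-butyl (2E)-4-{5-[(1E)-hept-1-en-1-yl]-3,3-dimethoxy-4-{[(4-methoxybenzyl)oxy]methyl}-6-oxocyclohexa-1,4-dien-1-yl}-2-methylbut-2-enoate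
Conditions: PhI(OAc)2, MeOH, 0 °C; NaHCO3
Reagents that add atoms: methanol, CO
Why: oxidative dearomatisation of a 4-methoxyphenol by the hypervalent iodine reagent in methanol places the second methoxy group on the methoxy-bearing carbon, so the quinone monoketal with the free carbonyl at the former phenol carbon should form.

**Step 10**
Reactants: 26 tert-butyl (2E)-4-{5-[(1E)-hept-1-en-1-yl]-3,3-dimethoxy-4-{[(4-methoxybenzyl)oxy]methyl}-6-oxocyclohexa-1,4-dien-1-yl}-2-methylbut-2-enoate
Product: 27 tert-butyl (2E)-4-{5-[(1E)-hept-1-en-1-yl]-4-(hydroxymethyl)-3,3-dimethoxy-6-oxocyclohexa-1,4-dien-1-yl}-2-methylbut-2-enoate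
Conditions: DDQ (1.2 equiv), CH2Cl2–pH 7 phosphate buffer, 0 °C
Reagents that add atoms: none
Why: oxidative cleavage of the electron-rich 4-methoxybenzyl ether by DDQ at neutral pH should spare the electron-poor dienone and its acid-labile ketal.

**Step 11**
Reactants: 27 tert-butyl (2E)-4-{5-[(1E)-hept-1-en-1-yl]-4-(hydroxymethyl)-3,3-dimethoxy-6-oxocyclohexa-1,4-dien-1-yl}-2-methylbut-2-enoate
Product: 28 tert-butyl (2E)-4-[(1S,6R)-3-[(1E)-hept-1-en-1-yl]-4-(hydroxymethyl)-5,5-dimethoxy-2-oxo-7-oxabicyclo[4.1.0]hept-3-en-1-yl]-2-methylbut-2-enoate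
Conditions: Ph3COOH, NaN(SiMe3)2, the enantiomer of diisopropyl tartrate that gives (1S,6R)-28, 4 Å molecular sieves, toluene, −55 to −40 °C
Reagents that add atoms: triphenylmethyl hydroperoxide, OOC(c1ccccc1)(c1ccccc1)c1ccccc1
Why: in this tartrate-mediated nucleophilic (Weitz–Scheffer-type) epoxidation the sodium alkoxide of the hydroxymethyl group should anchor the chiral tartrate–peroxide aggregate, the peroxide should add only to the unsubstituted β-carbon next to the ketal (the other β-carbon is fully substituted), and ring closure then sets both oxirane stereocentres (1S,6R) together on the face chosen by the tartrate.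

**Step 12**
Reactants: 28 tert-butyl (2E)-4-[(1S,6R)-3-[(1E)-hept-1-en-1-yl]-4-(hydroxymethyl)-5,5-dimethoxy-2-oxo-7-oxabicyclo[4.1.0]hept-3-en-1-yl]-2-methylbut-2-enoate
Product: 29 (2E)-4-[(1S,6R)-3-[(1E)-hept-1-en-1-yl]-4-(hydroxymethyl)-2,5-dioxo-7-oxabicyclo[4.1.0]hept-3-en-1-yl]-2-methylbut-2-enoic acid
Conditions: CF3CO2H–CH2Cl2–H2O (10:10:1), 0 °C to rt; aqueous work-up
Reagents that add atoms: water, O
Why: acidolysis should hydrolyse the dimethyl ketal and cleave the tert-butyl ester in one operation, while the oxirane, flanked by two carbonyl groups, is deactivated towards acid opening.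

**Step 13**
Reactants: 29 (2E)-4-[(1S,6R)-3-[(1E)-hept-1-en-1-yl]-4-(hydroxymethyl)-2,5-dioxo-7-oxabicyclo[4.1.0]hept-3-en-1-yl]-2-methylbut-2-enoic acid
Product: 30 (2E)-4-[(1S,5R,6S)-3-[(1E)-hept-1-en-1-yl]-5-hydroxy-4-(hydroxymethyl)-2-oxo-7-oxabicyclo[4.1.0]hept-3-en-1-yl]-2-methylbut-2-enoic acid
Conditions: i-Bu2AlH (4.5 equiv), THF, −78 °C; aq. KNaC4H4O6 (sodium potassium tartrate), then pH 3 citrate buffer
Reagents that add atoms: none
Why: once the acid and the primary alcohol are aluminium salts, hydride should go 1,2 to the less hindered carbonyl next to the hydroxymethyl-bearing carbon and, with aluminium held by the primary alkoxide and the oxirane oxygen, on the face of the oxirane oxygen, giving the (5R) alcohol anti to the epoxide (hydroxyl-directed reduction, in line with the behaviour of related hydroxymethyl epoxyquinones).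

**Compound list**
1 | hept-1-yne | CCCCCC#C | starting material
2 | (E)-hept-1-enylzirconocene chloride | CCCCC/C=C/[Zr](Cl)(C1C=CC=C1)C1C=CC=C1 | intermediate
3 | (E)-1-iodohept-1-ene | CCCCC/C=C/I | intermediate
4 | diisopropyl squarate, 3,4-di(propan-2-yloxy)cyclobut-3-ene-1,2-dione | CC(C)OC1=C(OC(C)C)C(=O)C1=O | starting material
5 | (E)-hept-1-enyllithium | CCCCC/C=C/[Li] | intermediate
6 | lithium 1-[(1E)-hept-1-en-1-yl]-4-oxo-2,3-di(propan-2-yloxy)cyclobut-2-en-1-olate | CCCCC/C=C/C1(O[Li])C(=O)C(OC(C)C)=C1OC(C)C | intermediate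
7 | 3-[(1E)-hept-1-en-1-yl]-4-(propan-2-yloxy)cyclobut-3-ene-1,2-dione | CCCCC/C=C/C1=C(OC(C)C)C(=O)C1=O | intermediate
8 | (E)-1,2-bis(tributylstannyl)ethene | CCCC[Sn](CCCC)(CCCC)/C=C/[Sn](CCCC)(CCCC)CCCC | starting material
9 | allyl bromide, 3-bromoprop-1-ene | C=CCBr | starting material
10 | tributyl[(1E)-penta-1,4-dien-1-yl]stannane | C=CC/C=C/[Sn](CCCC)(CCCC)CCCC | intermediate
11 | (E)-penta-1,4-dienyllithium | C=CC/C=C/[Li] | intermediate
12 | lithium 3-[(1E)-hept-1-en-1-yl]-4-oxo-1-[(1E)-penta-1,4-dien-1-yl]-2-(propan-2-yloxy)cyclobut-2-en-1-olate | CCCCC/C=C/C1=C(OC(C)C)C(O[Li])(/C=C/CC=C)C1=O | intermediate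
13 | 2-[(1E)-hept-1-en-1-yl]-4-methoxy-4-[(1E)-penta-1,4-dien-1-yl]-3-(propan-2-yloxy)cyclobut-2-en-1-one (racemic) | CCCCC/C=C/C1=C(OC(C)C)C(OC)(/C=C/CC=C)C1=O | intermediate
14 | tributyl(iodomethyl)stannane | CCCC[Sn](CI)(CCCC)CCCC | starting material
15 | (4-methoxyphenyl)methanol | COc1ccc(CO)cc1 | starting material
16 | sodium (4-methoxyphenyl)methanolate | COc1ccc(C[O-])cc1.[Na+] | intermediate
17 | tributyl{[(4-methoxybenzyl)oxy]methyl}stannane | CCCC[Sn](COCc1ccc(OC)cc1)(CCCC)CCCC | intermediate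
18 | {[(4-methoxybenzyl)oxy]methyl}lithium | [Li]COCc1ccc(OC)cc1 | intermediate
19 | lithium 2-[(1E)-hept-1-en-1-yl]-4-methoxy-1-{[(4-methoxybenzyl)oxy]methyl}-4-[(1E)-penta-1,4-dien-1-yl]-3-(propan-2-yloxy)cyclobut-2-en-1-olate | CCCCC/C=C/C1=C(OC(C)C)C(OC)(/C=C/CC=C)C1(O[Li])COCc2ccc(OC)cc2 | intermediate
20 | 2-[(1E)-hept-1-en-1-yl]-4-methoxy-3-{[(4-methoxybenzyl)oxy]methyl}-4-[(1E)-penta-1,4-dien-1-yl]cyclobut-2-en-1-one (racemic) | CCCCC/C=C/C1=C(COCc2ccc(OC)cc2)C(OC)(/C=C/CC=C)C1=O | intermediate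
21 | (3Z,5E)-2-[(1E)-hept-1-en-1-yl]-4-methoxy-3-{[(4-methoxybenzyl)oxy]methyl}nona-1,3,5,8-tetraen-1-one (dienylketene) | O=C=C(/C=C/CCCCC)/C(COCc1ccc(OC)cc1)=C(OC)\C=C\CC=C | intermediate
22 | 2-[(1E)-hept-1-en-1-yl]-4-methoxy-3-{[(4-methoxybenzyl)oxy]methyl}-6-(prop-2-en-1-yl)cyclohexa-2,4-dien-1-one (racemic) | O=C1C(/C=C/CCCCC)=C(COCc2ccc(OC)cc2)C(OC)=CC1CC=C | intermediate
23 | 2-[(1E)-hept-1-en-1-yl]-4-methoxy-3-{[(4-methoxybenzyl)oxy]methyl}-6-(prop-2-en-1-yl)phenol | Oc1c(CC=C)cc(OC)c(COCc2ccc(OC)cc2)c1/C=C/CCCCC | intermediate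
24 | tert-butyl methacrylate, tert-butyl 2-methylprop-2-enoate | CC(=C)C(=O)OC(C)(C)C | starting material
25 | tert-butyl (2E)-4-{3-[(1E)-hept-1-en-1-yl]-2-hydroxy-5-methoxy-4-{[(4-methoxybenzyl)oxy]methyl}phenyl}-2-methylbut-2-enoate | Oc1c(C/C=C(\C)C(=O)OC(C)(C)C)cc(OC)c(COCc2ccc(OC)cc2)c1/C=C/CCCCC | intermediate
26 | tert-butyl (2E)-4-{5-[(1E)-hept-1-en-1-yl]-3,3-dimethoxy-4-{[(4-methoxybenzyl)oxy]methyl}-6-oxocyclohexa-1,4-dien-1-yl}-2-methylbut-2-enoate | O=C1C(C/C=C(\C)C(=O)OC(C)(C)C)=CC(OC)(OC)C(COCc2ccc(OC)cc2)=C1/C=C/CCCCC | intermediate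
27 | tert-butyl (2E)-4-{5-[(1E)-hept-1-en-1-yl]-4-(hydroxymethyl)-3,3-dimethoxy-6-oxocyclohexa-1,4-dien-1-yl}-2-methylbut-2-enoate | O=C1C(C/C=C(\C)C(=O)OC(C)(C)C)=CC(OC)(OC)C(CO)=C1/C=C/CCCCC | intermediate
28 | tert-butyl (2E)-4-[(1S,6R)-3-[(1E)-hept-1-en-1-yl]-4-(hydroxymethyl)-5,5-dimethoxy-2-oxo-7-oxabicyclo[4.1.0]hept-3-en-1-yl]-2-methylbut-2-enoate | CCCCC/C=C/C1=C(CO)C(OC)(OC)[C@@H]2O[C@]2(C/C=C(\C)C(=O)OC(C)(C)C)C1=O | intermediate
29 | (2E)-4-[(1S,6R)-3-[(1E)-hept-1-en-1-yl]-4-(hydroxymethyl)-2,5-dioxo-7-oxabicyclo[4.1.0]hept-3-en-1-yl]-2-methylbut-2-enoic acid | CCCCC/C=C/C1=C(CO)C(=O)[C@@H]2O[C@]2(C/C=C(\C)C(=O)O)C1=O | intermediate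
30 | (2E)-4-[(1S,5R,6S)-3-[(1E)-hept-1-en-1-yl]-5-hydroxy-4-(hydroxymethyl)-2-oxo-7-oxabicyclo[4.1.0]hept-3-en-1-yl]-2-methylbut-2-enoic acid | CCCCC/C=C/C1=C(CO)[C@@H](O)[C@@H]2O[C@]2(C/C=C(\C)C(=O)O)C1=O | target

**Step count**
Total: 13 steps. Longest linear sequence: 11 steps (1, 2, 4, 6, 7, 8, 9, 10, 11, 12, 13).

**Steps most likely to fail**

Step 11. The α-substituted enone may react slowly, the facial discrimination by the tartrate aggregate may be insufficient, and the 2-alkenyl dienone may dimerise before it is epoxidised. The fallback replaces reagent control by auxiliary control and sets out from 27. Acid-catalysed ketal exchange with (2S,4S)-pentane-2,4-diol (PPTS, benzene, 50 °C; the diol antipode is chosen to match) would give the (2S,4S)-pentane-2,4-diyl ketal analogue of 27 F1. Epoxidation with t-BuOOH and DBU should then be diastereoselective, because one methyl group of the dioxane shields one face of the β-carbon, and would give the (2S,4S)-pentane-2,4-diyl ketal analogue of 28 F2. CF3CO2H–CH2Cl2–H2O would hydrolyse the ketal and the ester, and the route is rejoined at 29.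

Step 13. Hydride may attack from the face away from the oxirane oxygen (giving the 5S epimer) or at the other carbonyl. The fallback makes the syn alcohol on purpose and inverts it, setting out from 28. Mild hydrolysis of the ketal alone (1 M HCl–THF, 0 °C) would give the tert-butyl ester of 29 F3. Luche reduction (NaBH4, CeCl3·7H2O, MeOH, −78 °C), expected to go anti to the oxirane at the less hindered carbonyl, would give the (1S,5S,6S) syn diol tert-butyl ester F4. A double Mitsunobu reaction with 4-nitrobenzoic acid (PPh3, DIAD, THF) would esterify the primary alcohol and invert the secondary carbinol, giving the (1S,5R,6S) bis(4-nitrobenzoate) F5. Brief methanolysis (K2CO3, MeOH, 0 °C) would give the tert-butyl ester of 30 F6. CF3CO2H–CH2Cl2 then cleaves the ester, and the route is rejoined at 30.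

Step 8. The allyl group may isomerise into conjugation with the arene, the heptenyl alkene may enter the metathesis, and the free phenol may slow the catalyst. The fallback moves the metathesis to a fragment with a single reactive alkene and sets out from 10. Cross-metathesis of 10 with 24 (same catalyst) would give tert-butyl (2E,5E)-2-methyl-6-(tributylstannyl)hexa-2,5-dienoate F7, and I2 would convert it into tert-butyl (2E,5E)-6-iodo-2-methylhexa-2,5-dienoate F8. Iodine–magnesium exchange with i-PrMgCl·LiCl at −40 °C, which tolerates the ester, would give [(1E,4E)-6-tert-butoxy-5-methyl-6-oxohexa-1,4-dien-1-yl]magnesium chloride F9. Its addition to 7, at the same carbonyl as in step 4, would give tert-butyl (2E,5E)-6-{3-[(1E)-hept-1-en-1-yl]-1-hydroxy-4-oxo-2-(propan-2-yloxy)cyclobut-2-en-1-yl}-2-methylhexa-2,5-dienoate F10. MeI with Ag2O would give the corresponding 1-methoxy compound F11. Addition of 18 at −78 °C and acid work-up as in step 6 would give tert-butyl (2E,5E)-6-{3-[(1E)-hept-1-en-1-yl]-1-methoxy-2-{[(4-methoxybenzyl)oxy]methyl}-4-oxocyclobut-2-en-1-yl}-2-methylhexa-2,5-dienoate F12. Thermolysis as in step 7 then gives the arene with the complete side chain, and the route is rejoined at 25.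

**Further compounds**
F1 | step 11 | (2S,4S)-pentane-2,4-diyl ketal analogue of 27, tert-butyl (2E)-4-[(2S,4S)-10-[(1E)-hept-1-en-1-yl]-11-(hydroxymethyl)-2,4-dimethyl-9-oxo-1,5-dioxaspiro[5.5]undeca-7,10-dien-8-yl]-2-methylbut-2-enoate | C[C@H]1C[C@H](C)OC2(O1)C=C(C/C=C(\C)C(=O)OC(C)(C)C)C(=O)C(/C=C/CCCCC)=C2CO
F2 | step 11 | (2S,4S)-pentane-2,4-diyl ketal analogue of 28 (same oxirane configuration as 28) | C[C@H]1C[C@H](C)OC2(O1)[C@@H]3O[C@]3(C/C=C(\C)C(=O)OC(C)(C)C)C(=O)C(/C=C/CCCCC)=C2CO
F3 | step 13 | tert-butyl (2E)-4-[(1S,6R)-3-[(1E)-hept-1-en-1-yl]-4-(hydroxymethyl)-2,5-dioxo-7-oxabicyclo[4.1.0]hept-3-en-1-yl]-2-methylbut-2-enoate | CCCCC/C=C/C1=C(CO)C(=O)[C@@H]2O[C@]2(C/C=C(\C)C(=O)OC(C)(C)C)C1=O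
F4 | step 13 | tert-butyl (2E)-4-[(1S,5S,6S)-3-[(1E)-hept-1-en-1-yl]-5-hydroxy-4-(hydroxymethyl)-2-oxo-7-oxabicyclo[4.1.0]hept-3-en-1-yl]-2-methylbut-2-enoate | CCCCC/C=C/C1=C(CO)[C@H](O)[C@@H]2O[C@]2(C/C=C(\C)C(=O)OC(C)(C)C)C1=O
F5 | step 13 | tert-butyl (2E)-4-[(1S,5R,6S)-3-[(1E)-hept-1-en-1-yl]-5-(4-nitrobenzoyloxy)-4-[(4-nitrobenzoyloxy)methyl]-2-oxo-7-oxabicyclo[4.1.0]hept-3-en-1-yl]-2-methylbut-2-enoate | CCCCC/C=C/C1=C(COC(=O)c3ccc(cc3)[N+](=O)[O-])[C@@H](OC(=O)c3ccc(cc3)[N+](=O)[O-])[C@@H]2O[C@]2(C/C=C(\C)C(=O)OC(C)(C)C)C1=O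
F6 | step 13 | tert-butyl (2E)-4-[(1S,5R,6S)-3-[(1E)-hept-1-en-1-yl]-5-hydroxy-4-(hydroxymethyl)-2-oxo-7-oxabicyclo[4.1.0]hept-3-en-1-yl]-2-methylbut-2-enoate | CCCCC/C=C/C1=C(CO)[C@@H](O)[C@@H]2O[C@]2(C/C=C(\C)C(=O)OC(C)(C)C)C1=O
F7 | step 8 | tert-butyl (2E,5E)-2-methyl-6-(tributylstannyl)hexa-2,5-dienoate | CCCC[Sn](CCCC)(CCCC)/C=C/C/C=C(\C)C(=O)OC(C)(C)C
F8 | step 8 | tert-butyl (2E,5E)-6-iodo-2-methylhexa-2,5-dienoate | I/C=C/C/C=C(\C)C(=O)OC(C)(C)C
F9 | step 8 | [(1E,4E)-6-tert-butoxy-5-methyl-6-oxohexa-1,4-dien-1-yl]magnesium chloride | Cl[Mg]/C=C/C/C=C(\C)C(=O)OC(C)(C)C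
F10 | step 8 | tert-butyl (2E,5E)-6-{3-[(1E)-hept-1-en-1-yl]-1-hydroxy-4-oxo-2-(propan-2-yloxy)cyclobut-2-en-1-yl}-2-methylhexa-2,5-dienoate (racemic) | CCCCC/C=C/C1=C(OC(C)C)C(O)(/C=C/C/C=C(\C)C(=O)OC(C)(C)C)C1=O
F11 | step 8 | tert-butyl (2E,5E)-6-{3-[(1E)-hept-1-en-1-yl]-1-methoxy-4-oxo-2-(propan-2-yloxy)cyclobut-2-en-1-yl}-2-methylhexa-2,5-dienoate (racemic) | CCCCC/C=C/C1=C(OC(C)C)C(OC)(/C=C/C/C=C(\C)C(=O)OC(C)(C)C)C1=O
F12 | step 8 | tert-butyl (2E,5E)-6-{3-[(1E)-hept-1-en-1-yl]-1-methoxy-2-{[(4-methoxybenzyl)oxy]methyl}-4-oxocyclobut-2-en-1-yl}-2-methylhexa-2,5-dienoate (racemic) | CCCCC/C=C/C1=C(COCc2ccc(OC)cc2)C(OC)(/C=C/C/C=C(\C)C(=O)OC(C)(C)C)C1=O
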